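**Strategy.** Everything rests on cutting the C9–C10 bond of ring B (C5–C10, labdane numbering) as an Ireland–Claisen ring contraction. The silyl ketene acetal of a 6-cyclohexenyl mevalonolactone, whose ring oxygen sits on C6, shifts C9 onto C10 through the obligatory boat array. One operation closes ring B, builds the C10 quaternary centre, places C11 on C9 trans to the C10 methyl, carries the C8 carbinol intact and leaves a 5,6-alkene for later hydroboration to the C6 oxygen. The step exploits the 1,3-relation of the C6 and C8 oxygens and the trans disposition of C11 and the C10 methyl. The precursor is a trans-4-hydroxy-4-methyl δ-lactone bearing ring A at C6, made from 2,2-dimethylcyclohexane-1,3-dione.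

Key step: step 9

Remark on numbering: atom numbers are the labdane numbers of the target (ring A = C1–C5, C10; ring B = C5–C10; C11 on C9; C17 = methyl on C8; C20 = methyl on C10).
Assumption: 2-methylallylmagnesium chloride, Ipc2BOMe derived from (−)-α-pinene and 2-(bromomethyl)buta-1,3-diene are taken as purchasable reagents; the C3 oxygen is carried as a dioxolane and revealed last.

Step 1
Reactants: 1 2,2-dimethylcyclohexane-1,3-dione
Product: 2 6,6-dimethyl-1,4-dioxaspiro[4.5]decan-7-one
Conditions: HOCH2CH2OH (1 equiv), p-TsOH·H2O (cat.), PhMe, reflux, Dean–Stark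
Reagents that add atoms: ethylene glycol OCCO
Why: Acid-catalysed ketalisation of the non-enolisable diketone should stop after one carbonyl, because the remaining one is then flanked by a quaternary carbon and the dioxolane (desymmetrising monoketalisation).

Step 2
Reactants: 2 6,6-dimethyl-1,4-dioxaspiro[4.5]decan-7-one
Product: 3 6,6,8-trimethyl-1,4-dioxaspiro[4.5]decan-7-one (racemic)
Conditions: LiN(iPr)2, THF, −78 °C; MeI, −78 → 0 °C
Reagents that add atoms: iodomethane CI
Why: The ketone has a single enolisable position, so lithium enolate alkylation installs the future C20 methyl there; the new stereocentre is irrelevant because it becomes sp2 in step 3.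

Step 3
Reactants: 3 6,6,8-trimethyl-1,4-dioxaspiro[4.5]decan-7-one
Product: 4 6,6,8-trimethyl-1,4-dioxaspiro[4.5]dec-7-en-7-yl trifluoromethanesulfonate
Conditions: KN(SiMe3)2, THF, −78 °C; PhNTf2, −78 → 0 °C
Reagents that add atoms: N-phenylbis(trifluoromethanesulfonimide) O=S(=O)(N(c1ccccc1)S(=O)(=O)C(F)(F)F)C(F)(F)F
Why: Only the methyl-bearing α-carbon can be deprotonated, so O-sulfonylation of the tetrasubstituted enolate gives one regioisomer (enol triflate formation).

Step 4
Reactants: 4 6,6,8-trimethyl-1,4-dioxaspiro[4.5]dec-7-en-7-yl trifluoromethanesulfonate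
Product: 5 6,6,8-trimethyl-1,4-dioxaspiro[4.5]dec-7-ene-7-carbaldehyde
Conditions: Pd(PPh3)4 (cat.), CO (3 atm), Bu3SnH (slow addition), LiCl, THF, 50 °C
Reagents that add atoms: carbon monoxide [C-]#[O+]
Why: Oxidative addition of zerovalent palladium into the vinyl triflate, CO insertion and hydride transfer from tin should give the enal (reductive carbonylation of a vinyl triflate).

Step 5
Reactants: 5 6,6,8-trimethyl-1,4-dioxaspiro[4.5]dec-7-ene-7-carbaldehyde
Product: 6 (R)-3-methyl-1-(6,6,8-trimethyl-1,4-dioxaspiro[4.5]dec-7-en-7-yl)but-3-en-1-ol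
Conditions: Ipc2BOMe from (−)-α-pinene, CH2=C(CH3)CH2MgCl, Et2O, −78 → 23 °C; 5, −78 °C; NaOH, H2O2
Reagents that add atoms: 2-methylallylmagnesium chloride CC(=C)C[Mg]Cl
Why: Brown allylboration through a chair six-membered transition state, in which the isopinocampheyl groups from (−)-α-pinene direct the methallyl group to the Re face of the aldehyde and so set the (R)-carbinol at C6.

Step 6
Reactants: 6 (R)-3-methyl-1-(6,6,8-trimethyl-1,4-dioxaspiro[4.5]dec-7-en-7-yl)but-3-en-1-ol
Product: 7 (R)-3-methyl-1-(6,6,8-trimethyl-1,4-dioxaspiro[4.5]dec-7-en-7-yl)but-3-en-1-yl acrylate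
Conditions: CH2=CHCOCl, Et3N, DMAP (cat.), CH2Cl2, 0 °C
Reagents that add atoms: acryloyl chloride C=CC(=O)Cl
Why: DMAP-catalysed O-acylation of the secondary alcohol by the acid chloride (esterification) leaves the stereocentre untouched.

Step 7
Reactants: 7 (R)-3-methyl-1-(6,6,8-trimethyl-1,4-dioxaspiro[4.5]dec-7-en-7-yl)but-3-en-1-yl acrylate
Product: 8 (R)-4-methyl-6-(6,6,8-trimethyl-1,4-dioxaspiro[4.5]dec-7-en-7-yl)-5,6-dihydro-2H-pyran-2-one
Conditions: second-generation Grubbs catalyst (cat.), PhMe, 80 °C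
Reagents that add atoms: none
Why: Ring-closing metathesis between the acrylate and the 1,1-disubstituted alkene should close the unsaturated δ-lactone with loss of ethylene, the tetrasubstituted ring alkene being inert.

Step 8
Reactants: 8 (R)-4-methyl-6-(6,6,8-trimethyl-1,4-dioxaspiro[4.5]dec-7-en-7-yl)-5,6-dihydro-2H-pyran-2-one
Product: 10 (4S,6R)-4-hydroxy-4-methyl-6-(6,6,8-trimethyl-1,4-dioxaspiro[4.5]dec-7-en-7-yl)tetrahydro-2H-pyran-2-one, via β-boryl lactone 9 (not isolated)
Conditions: CuCl (cat.), DPEphos, NaOtBu (cat.), B2pin2, MeOH, THF, 23 °C; then H2O2, aq. NaHCO3, 0 °C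
Reagents that add atoms: hydrogen peroxide OO (hydroxyl oxygen); bis(pinacolato)diboron CC1(C)OB(OC1(C)C)B1OC(C)(C)C(C)(C)O1 (boryl group of 9 only, replaced on oxidation)
Why: Copper-catalysed conjugate borylation of the β,β-disubstituted lactone should occur by axial attack anti to the pseudo-equatorial C6 substituent, and stereoretentive C–B oxidation then gives the tertiary alcohol trans to that substituent (4S, the future C8).

Step 9
Reactants: 10 (4S,6R)-4-hydroxy-4-methyl-6-(6,6,8-trimethyl-1,4-dioxaspiro[4.5]dec-7-en-7-yl)tetrahydro-2H-pyran-2-one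
Product: 13 (8S,9R,10S)-3,3-ethylenedioxy-8-(triethylsilyloxy)-12,13,14,15,16-pentanorlabd-5-en-11-oic acid, via bis(triethylsilyl) ketene acetal 11 (not isolated), via triethylsilyl ester 12 (not isolated)
Conditions: LiN(iPr)2 (2.5 equiv), THF, −78 °C; Et3SiCl, DMPU, −78 → 23 °C; PhMe, 110 °C; then aq. citric acid
Reagents that add atoms: chlorotriethylsilane CC[Si](Cl)(CC)CC
Why: Two equivalents of base give the alkoxide–enolate dianion, which is silylated on both oxygens to the cyclic ketene acetal 11; on heating, a concerted suprafacial [3,3]-sigmatropic shift breaks the allylic C6–O bond and joins C9 to C10, and mild hydrolysis of silyl ester 12 frees the acid. The closest known reaction type is the Ireland–Claisen ring contraction of 6-alkenyl δ-lactone silyl ketene acetals to cyclohex-3-enecarboxylic acids. Ring B is closed as a six-membered carbocycle through the bicyclo[2.2.2]-like boat transition state that the endocyclic ketene acetal enforces, since a chair would need a trans double bond in the new ring. The C10 quaternary centre is set by chirality transfer from the (R)-configured C6–O bond, C9 by the boat array, which puts the carboxyl carbon C11 anti to the C10 methyl, and C8 is carried over with its methyl cis to the C10 methyl. The step needs the rearrangement to outrun β-elimination of the C8 oxygen and silyl migration in a crowded array in which the C8 and C10 methyls become 1,3-diaxial; enolisation as the dianion, whose alkoxide cannot leave, and the acceleration by the 2-silyloxy substituent should secure this.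

Step 10
Reactants: 13 (8S,9R,10S)-3,3-ethylenedioxy-8-(triethylsilyloxy)-12,13,14,15,16-pentanorlabd-5-en-11-oic acid
Product: 15 (5S,6R,8S,9S,10R)-3,3-ethylenedioxy-8-(triethylsilyloxy)-12,13,14,15,16-pentanorlabdane-6,11-diol, via alkylborane 14 (not isolated)
Conditions: BH3·THF (excess), THF, 0 → 23 °C; then NaOH, H2O2
Reagents that add atoms: hydrogen peroxide OO
Why: BH3 reduces the acid to the primary alcohol and adds syn across the 5,6-alkene with boron on C6 from the face opposite the axial methyls on C4, C8 and C10, so stereoretentive oxidation gives the equatorial 6-OH and the trans ring fusion at C5 (hydroboration–oxidation).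

Step 11
Reactants: 15 (5S,6R,8S,9S,10R)-3,3-ethylenedioxy-8-(triethylsilyloxy)-12,13,14,15,16-pentanorlabdane-6,11-diol
Product: 16 (5S,6R,8S,9R,10R)-3,3-ethylenedioxy-11-iodo-8-(triethylsilyloxy)-12,13,14,15,16-pentanorlabdan-6-ol
Conditions: I2, PPh3, imidazole, PhMe, 60 °C
Reagents that add atoms: iodine II
Why: Appel-type iodination should convert only the primary alcohol, through its alkoxyphosphonium salt and SN2 attack of iodide, while the hindered secondary hydroxyl and the silylated tertiary oxygen stay inert.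

Step 12
Reactants: 16 (5S,6R,8S,9R,10R)-3,3-ethylenedioxy-11-iodo-8-(triethylsilyloxy)-12,13,14,15,16-pentanorlabdan-6-ol
Product: 17 (5S,6R,8S,9R,10R)-3,3-ethylenedioxy-8-(triethylsilyloxy)labda-13(16),14-dien-6-ol
Conditions: CH2=C(CH=CH2)CH2MgBr (from the bromide and Mg, THF, 3 equiv), Li2CuCl4 (cat.), THF, −20 → 23 °C
Reagents that add atoms: 2-(bromomethyl)buta-1,3-diene C=CC(=C)CBr (as its Grignard reagent)
Why: Copper-catalysed Grignard cross-coupling with the primary iodide forms the C11–C12 bond, and because the allyl termini of the reagent are equivalent either mode of attack gives the 2-substituted butadiene, the first equivalent only deprotonating the C6 hydroxyl.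

Step 13
Reactants: 17 (5S,6R,8S,9R,10R)-3,3-ethylenedioxy-8-(triethylsilyloxy)labda-13(16),14-dien-6-ol
Product: 18 (5S,6R,8S,9R,10R)-3,3-ethylenedioxy-8-(triethylsilyloxy)labda-13(16),14-dien-6-yl acetate
Conditions: Ac2O, pyridine, DMAP (cat.), CH2Cl2, 23 °C
Reagents that add atoms: acetic anhydride CC(=O)OC(C)=O
Why: DMAP-catalysed acetylation should take the only free hydroxyl, the equatorial 6-OH, since the tertiary C8 oxygen is silylated.

Step 14
Reactants: 18 (5S,6R,8S,9R,10R)-3,3-ethylenedioxy-8-(triethylsilyloxy)labda-13(16),14-dien-6-yl acetate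
Product: 19 (5S,6R,8S,9R,10R)-6-acetoxy-8-hydroxylabda-13(16),14-dien-3-one
Conditions: 1 M HCl, THF, 23 °C
Reagents that add atoms: water O
Why: Dilute acid should hydrolyse the dioxolane to the C3 ketone and cleave the tertiary silyl ether (acetal hydrolysis and desilylation) under conditions that spare the acetate, the tertiary alcohol and the diene.

Step 15
Reactants: 19 (5S,6R,8S,9R,10R)-6-acetoxy-8-hydroxylabda-13(16),14-dien-3-one
Product: 20 (3R,5S,6R,8S,9R,10R)-6-acetoxylabda-13(16),14-diene-3,8-diol (target)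
Conditions: NaBH4, MeOH, 0 °C
Reagents that add atoms: none
Why: Hydride should attack the 4,4-dimethyl-3-ketone along the axial trajectory on the face opposite the C10 methyl, giving the equatorial (3R)-alcohol while acetate and diene are inert (chemoselective borohydride reduction).

**Compound list**

1 | 2,2-dimethylcyclohexane-1,3-dione | CC1(C)C(=O)CCCC1=O | starting material
2 | 6,6-dimethyl-1,4-dioxaspiro[4.5]decan-7-one | O=C1CCCC2(OCCO2)C1(C)C | intermediate
3 | 6,6,8-trimethyl-1,4-dioxaspiro[4.5]decan-7-one (racemic) | CC1CCC2(OCCO2)C(C)(C)C1=O | intermediate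
4 | 6,6,8-trimethyl-1,4-dioxaspiro[4.5]dec-7-en-7-yl trifluoromethanesulfonate | CC1=C(OS(=O)(=O)C(F)(F)F)C(C)(C)C2(CC1)OCCO2 | intermediate
5 | 6,6,8-trimethyl-1,4-dioxaspiro[4.5]dec-7-ene-7-carbaldehyde | CC1=C(C=O)C(C)(C)C2(CC1)OCCO2 | intermediate
6 | (R)-3-methyl-1-(6,6,8-trimethyl-1,4-dioxaspiro[4.5]dec-7-en-7-yl)but-3-en-1-ol | CC(=C)C[C@@H](O)C1=C(C)CCC2(OCCO2)C1(C)C | intermediate
7 | (R)-3-methyl-1-(6,6,8-trimethyl-1,4-dioxaspiro[4.5]dec-7-en-7-yl)but-3-en-1-yl acrylate | C=CC(=O)O[C@H](CC(C)=C)C1=C(C)CCC2(OCCO2)C1(C)C | intermediate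
8 | (R)-4-methyl-6-(6,6,8-trimethyl-1,4-dioxaspiro[4.5]dec-7-en-7-yl)-5,6-dihydro-2H-pyran-2-one | CC1=CC(=O)O[C@H](C1)C2=C(C)CCC3(OCCO3)C2(C)C | intermediate
9 | (4R,6R)-4-methyl-4-(4,4,5,5-tetramethyl-1,3,2-dioxaborolan-2-yl)-6-(6,6,8-trimethyl-1,4-dioxaspiro[4.5]dec-7-en-7-yl)tetrahydro-2H-pyran-2-one (boron trans to the C6 substituent) | C[C@@]1(B2OC(C)(C)C(C)(C)O2)CC(=O)O[C@H](C1)C3=C(C)CCC4(OCCO4)C3(C)C | intermediate (not isolated)
10 | (4S,6R)-4-hydroxy-4-methyl-6-(6,6,8-trimethyl-1,4-dioxaspiro[4.5]dec-7-en-7-yl)tetrahydro-2H-pyran-2-one | C[C@@]1(O)CC(=O)O[C@H](C1)C2=C(C)CCC3(OCCO3)C2(C)C | intermediate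
11 | (4S,6R)-4-methyl-2,4-bis(triethylsilyloxy)-6-(6,6,8-trimethyl-1,4-dioxaspiro[4.5]dec-7-en-7-yl)-5,6-dihydro-4H-pyran | C[C@@]1(O[Si](CC)(CC)CC)C=C(O[Si](CC)(CC)CC)O[C@H](C1)C2=C(C)CCC3(OCCO3)C2(C)C | intermediate (not isolated)
12 | triethylsilyl (8S,9R,10S)-3,3-ethylenedioxy-8-(triethylsilyloxy)-12,13,14,15,16-pentanorlabd-5-en-11-oate | CC[Si](CC)(CC)OC(=O)[C@@H]1[C@]2(C)CCC3(OCCO3)C(C)(C)C2=CC[C@]1(C)O[Si](CC)(CC)CC | intermediate (not isolated)
13 | (8S,9R,10S)-3,3-ethylenedioxy-8-(triethylsilyloxy)-12,13,14,15,16-pentanorlabd-5-en-11-oic acid (C11 trans to C20, C17 cis to C20) | OC(=O)[C@@H]1[C@]2(C)CCC3(OCCO3)C(C)(C)C2=CC[C@]1(C)O[Si](CC)(CC)CC | intermediate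
14 | 6-boryl-11-boryloxy adduct of 13 (boron on C6 and hydrogen on C5 on the face opposite C20) | BOC[C@@H]1[C@]2(C)CCC3(OCCO3)C(C)(C)[C@H]2[C@H](B)C[C@]1(C)O[Si](CC)(CC)CC | intermediate (not isolated)
15 | (5S,6R,8S,9S,10R)-3,3-ethylenedioxy-8-(triethylsilyloxy)-12,13,14,15,16-pentanorlabdane-6,11-diol | OC[C@@H]1[C@]2(C)CCC3(OCCO3)C(C)(C)[C@H]2[C@H](O)C[C@]1(C)O[Si](CC)(CC)CC | intermediate
16 | (5S,6R,8S,9R,10R)-3,3-ethylenedioxy-11-iodo-8-(triethylsilyloxy)-12,13,14,15,16-pentanorlabdan-6-ol | IC[C@@H]1[C@]2(C)CCC3(OCCO3)C(C)(C)[C@H]2[C@H](O)C[C@]1(C)O[Si](CC)(CC)CC | intermediate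
17 | (5S,6R,8S,9R,10R)-3,3-ethylenedioxy-8-(triethylsilyloxy)labda-13(16),14-dien-6-ol | C=CC(=C)CC[C@@H]1[C@]2(C)CCC3(OCCO3)C(C)(C)[C@H]2[C@H](O)C[C@]1(C)O[Si](CC)(CC)CC | intermediate
18 | (5S,6R,8S,9R,10R)-3,3-ethylenedioxy-8-(triethylsilyloxy)labda-13(16),14-dien-6-yl acetate | C=CC(=C)CC[C@@H]1[C@]2(C)CCC3(OCCO3)C(C)(C)[C@H]2[C@H](OC(C)=O)C[C@]1(C)O[Si](CC)(CC)CC | intermediate
19 | (5S,6R,8S,9R,10R)-6-acetoxy-8-hydroxylabda-13(16),14-dien-3-one | C=CC(=C)CC[C@@H]1[C@]2(C)CCC(=O)C(C)(C)[C@H]2[C@H](OC(C)=O)C[C@]1(C)O | intermediate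
20 | (3R,5S,6R,8S,9R,10R)-6-acetoxylabda-13(16),14-diene-3,8-diol (CNP0351600.2) | C=CC(=C)CC[C@@H]1[C@]2(C)CC[C@@H](O)C(C)(C)[C@H]2[C@H](OC(C)=O)C[C@]1(C)O | target

**Count and risks**

Total step count: 15. Longest linear sequence: 15 steps (from 1; the route is fully linear).

Steps most likely to fail:

1. Step 9 (key step). β-Elimination of the C8 silyloxy group from the enolate, or thermal decay of the ketene acetal, may outpace the congested boat rearrangement. The fallback runs the shift on the neutral allyl vinyl ether and sets out from 10. Silylation (Et3SiOTf, 2,6-lutidine) would give the triethylsilyl ether of the hydroxy lactone F1. Reduction with iBu2AlH at −78 °C would give the lactol F2. Dehydration with MsCl and Et3N would give the 6-alkenyl-3,4-dihydro-2H-pyran F3. Treatment with iBu3Al in CH2Cl2 should promote the aliphatic Claisen ring contraction through the same boat array and reduce the aldehyde in the flask to the C11 alcohol F4. Hydroboration–oxidation of F4 under the conditions of step 10 comes back to the route at 15.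

2. Step 12. Substitution at the β-branched C11 iodide may be too slow for the allylic Grignard reagent, so that deprotonation, elimination or intramolecular ether formation take over. The fallback builds the diene after the C–C bond and sets out from 16. Alkylation with 3-lithio-1-(trimethylsilyl)propyne (from 1-(trimethylsilyl)propyne and n-BuLi, THF/DMPU) would give the silylalkyne F5. K2CO3 in MeOH would give the terminal alkyne F6. Enyne cross-metathesis with ethylene (second-generation Grubbs catalyst, 1 atm) would convert the alkyne into the 2-substituted butadiene and come back to the route at 17.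

3. Step 8. Copper–boryl addition to the β,β-disubstituted lactone may be slow or poorly face-selective, or the lactone may be opened by methoxide. The fallback introduces the oxygen by epoxidation and reductive opening and sets out from 8. Nucleophilic epoxidation (H2O2, NaOH, MeOH, 0 °C) should give the epoxy lactone F7 with the oxygen anti to the C6 substituent. Reductive cleavage of the Cα–O bond with PhSeNa (from (PhSe)2 and NaBH4, EtOH, AcOH) comes back to the route at 10.

Further compounds

F1 | step 9 | (4S,6R)-4-methyl-4-(triethylsilyloxy)-6-(6,6,8-trimethyl-1,4-dioxaspiro[4.5]dec-7-en-7-yl)tetrahydro-2H-pyran-2-one | C[C@@]1(O[Si](CC)(CC)CC)CC(=O)O[C@H](C1)C2=C(C)CCC3(OCCO3)C2(C)C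
F2 | step 9 | (4S,6R)-4-methyl-4-(triethylsilyloxy)-6-(6,6,8-trimethyl-1,4-dioxaspiro[4.5]dec-7-en-7-yl)tetrahydro-2H-pyran-2-ol (lactol, anomer mixture) | C[C@@]1(O[Si](CC)(CC)CC)CC(O)O[C@H](C1)C2=C(C)CCC3(OCCO3)C2(C)C
F3 | step 9 | (2R,4S)-4-methyl-4-(triethylsilyloxy)-2-(6,6,8-trimethyl-1,4-dioxaspiro[4.5]dec-7-en-7-yl)-3,4-dihydro-2H-pyran | C[C@@]1(O[Si](CC)(CC)CC)C=CO[C@H](C1)C2=C(C)CCC3(OCCO3)C2(C)C
F4 | step 9 | (8S,9S,10S)-3,3-ethylenedioxy-8-(triethylsilyloxy)-12,13,14,15,16-pentanorlabd-5-en-11-ol | OC[C@@H]1[C@]2(C)CCC3(OCCO3)C(C)(C)C2=CC[C@]1(C)O[Si](CC)(CC)CC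
F5 | step 12 | (5S,6R,8S,9R,10R)-3,3-ethylenedioxy-8-(triethylsilyloxy)-14-(trimethylsilyl)-15,16-dinorlabd-13-yn-6-ol | C[Si](C)(C)C#CCC[C@@H]1[C@]2(C)CCC3(OCCO3)C(C)(C)[C@H]2[C@H](O)C[C@]1(C)O[Si](CC)(CC)CC
F6 | step 12 | (5S,6R,8S,9R,10R)-3,3-ethylenedioxy-8-(triethylsilyloxy)-15,16-dinorlabd-13-yn-6-ol | C#CCC[C@@H]1[C@]2(C)CCC3(OCCO3)C(C)(C)[C@H]2[C@H](O)C[C@]1(C)O[Si](CC)(CC)CC
F7 | step 8 | 3,4-epoxy-4-methyl-6-(6,6,8-trimethyl-1,4-dioxaspiro[4.5]dec-7-en-7-yl)tetrahydro-2H-pyran-2-one (6R, epoxide oxygen trans to the C6 substituent) | C[C@@]12O[C@@H]1C(=O)O[C@H](C2)C3=C(C)CCC4(OCCO4)C3(C)C
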